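**Plan**
1. Numbering (3,7-dioxabicyclo[3.3.0]octane): C1 (C–OH), C2 (CH–syringyl), O3, C4, C5 (CH), C6 (CH–guaiacyl), O7, C8. Ring A = C1/C5/C6/O7/C8, ring B = C1/C2/O3/C4/C5.
2. Retrosynthesis: O3–C2 is cut last, together with the C1–OH bond, back to the ring-A arylidene alcohol 14 (C1=C2 alkene, C4–OH free). Then C1–C5 is cut back to the epoxy aryl-propargyl ether 13, then the aryl–alkyne and O7–C8 bonds back to epoxy alcohol 7 and vanillin.
3. Forward: ring A arises first by a 5-exo-dig radical cyclisation with Cp2TiCl. Ring B arises last by an epoxidation / fluoride-triggered quinone-methide cascade that also frees both phenols.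
4. Enabling feature: C2 is benzylic and para to the syringyl phenol oxygen, vicinal to the tertiary carbinol C1, and 1,5 to the C4 hydroxyl. A C1–C2 oxirane on ring A is therefore a masked para-quinone methide whose collapse installs the C1–OH and the O3–C2 bond in one operation.
5. Stereochemistry: C6 from a Sharpless kinetic resolution; C5 trans to C6 in the radical cyclisation; C1 from the face of the epoxidation; C2 (aryl exo) and the cis fusion in the quinone-methide ring closure.

Key step: step 8

Remark: compound 5 is racemic and only its (S)-enantiomer is carried into 7; DMDO is used as a freshly prepared acetone solution (from acetone and KHSO5).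

**Step 1**
Reactants: 1 vanillin; 2 triisopropylsilyl chloride
Product: 3 3-methoxy-4-(triisopropylsilyloxy)benzaldehyde
Conditions: imidazole, DMF, rt
Reagents that add atoms: triisopropylsilyl chloride (2), CC(C)[Si](Cl)(C(C)C)C(C)C
Why: Imidazole-promoted silylation of the phenol; the hindered aryl silyl ether should survive the Grignard addition and the NaH alkylation and still fall to fluoride in the last step.

**Step 2**
Reactants: 3 3-methoxy-4-(triisopropylsilyloxy)benzaldehyde; 4 vinylmagnesium bromide
Product: 5 rac-1-[3-methoxy-4-(triisopropylsilyloxy)phenyl]prop-2-en-1-ol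
Conditions: THF, −78 to 0 °C; sat. aq. NH4Cl
Reagents that add atoms: vinylmagnesium bromide (4), C=C[Mg]Br
Why: Grignard 1,2-addition to the aldehyde gives the secondary allylic alcohol as the racemate, which is acceptable because the next step resolves it.

**Step 3**
Reactants: 5 rac-1-[3-methoxy-4-(triisopropylsilyloxy)phenyl]prop-2-en-1-ol; 6 tert-butyl hydroperoxide
Product: 7 (R)-[3-methoxy-4-(triisopropylsilyloxy)phenyl][(S)-oxiran-2-yl]methanol (erythro epoxy alcohol)
Conditions: Ti(OiPr)4 (15 mol%), D-(−)-diisopropyl tartrate (20 mol%), t-BuOOH (0.55 equiv, decane), 4 Å MS, CH2Cl2, −20 °C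
Reagents that add atoms: tert-butyl hydroperoxide (6), CC(C)(C)OO
Why: Sharpless kinetic resolution: with the D-(−)-tartrate the (S)-enantiomer of 5 should be epoxidised fast to the erythro epoxy alcohol, which fixes the carbinol centre (the future C6) by reagent control, while (R)-5 stays behind and is separated; the oxirane carbon becomes a radical in step 7, so only the carbinol centre has to be pure.

**Step 4**
Reactants: 7 erythro epoxy alcohol; 8 propargyl bromide
Product: 9 (S)-2-{(R)-[3-methoxy-4-(triisopropylsilyloxy)phenyl](prop-2-yn-1-yloxy)methyl}oxirane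
Conditions: NaH, Bu4NI (cat.), THF, 0 °C to rt
Reagents that add atoms: propargyl bromide (8), C#CCBr
Why: Williamson ether synthesis on the sodium alkoxide in aprotic THF, where alkylation by the reactive propargylic bromide should outrun Payne rearrangement of the epoxy alkoxide; no stereocentre is touched.

**Step 5**
Reactants: 10 4-bromo-2,6-dimethoxyphenol; 11 tert-butyldimethylsilyl chloride
Product: 12 (4-bromo-2,6-dimethoxyphenoxy)(tert-butyl)dimethylsilane
Conditions: imidazole, DMF, 40 °C
Reagents that add atoms: tert-butyldimethylsilyl chloride (11), CC(C)(C)[Si](C)(C)Cl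
Why: Silylation of the flanked phenol masks the syringyl oxygen as a fluoride-labile group that later serves as the trigger of the key step.

**Step 6**
Reactants: 9 epoxy propargyl ether; 12 (4-bromo-2,6-dimethoxyphenoxy)(tert-butyl)dimethylsilane
Product: 13 (S)-2-{(R)-[3-methoxy-4-(triisopropylsilyloxy)phenyl]({3-[4-(tert-butyldimethylsilyloxy)-3,5-dimethoxyphenyl]prop-2-yn-1-yl}oxy)methyl}oxirane
Conditions: PdCl2(PhCN)2 (3 mol%), P(t-Bu)3 (6 mol%), CuI (2 mol%), i-Pr2NH, dioxane, rt
Reagents that add atoms: none
Why: Sonogashira coupling of the terminal alkyne with the unhindered aryl bromide; a bulky-phosphine zerovalent palladium catalyst should allow room temperature, which the oxirane and both aryl silyl ethers tolerate.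

**Step 7**
Reactants: 13 epoxy aryl-propargyl ether
Product: 14 {(2S,3R,4E)-4-[4-(tert-butyldimethylsilyloxy)-3,5-dimethoxybenzylidene]-2-[3-methoxy-4-(triisopropylsilyloxy)phenyl]tetrahydrofuran-3-yl}methanol
Conditions: Cp2TiCl2 (2.5 equiv), Zn dust, THF, rt, slow addition of the green Cp2TiCl solution to 13; then cold 1 M HCl
Reagents that add atoms: none
Why: Reductive opening of the oxirane by Cp2TiCl (trivalent titanium) at the more substituted carbon should give the secondary radical at C5, which closes ring A by 5-exo-dig radical cyclisation onto the aryl alkyne (C1–C5 bond); C5 is set trans to the C6 aryl group in a chair-like transition state with both substituents pseudo-equatorial, and reduction and protonation of the linear aryl-stabilised vinyl radical from the less hindered C8 side should give mainly the E alkene, although step 8 tolerates either geometry.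

**Step 8**
Reactants: 14 ring-A arylidene alcohol; 15 dimethyldioxirane
Product: 18 fraxiresinol, via spiro-oxirane 16 (not isolated), via para-quinone methide 17 (not isolated)
Conditions: DMDO (1.2 equiv, acetone), CH2Cl2, −40 to −10 °C; evaporate cold; then TBAF (3 equiv), THF (high dilution), 0 °C to rt, Ar; AcOH quench
Reagents that add atoms: dimethyldioxirane (15), CC1(C)OO1
Why: DMDO should transfer oxygen in a concerted way to the electron-rich C1=C2 alkene on the ring-A face anti to the C5 hydroxymethyl group to give oxirane 16; fluoride then frees both phenols, the syringyl phenoxide para to C2 pushes open the C2–O bond to give para-quinone methide 17 with the C1 oxygen in place, and the C4 hydroxyl adds to C2 (oxa-1,6-addition) to form the O3–C2 bond with rearomatisation. The closest known reaction types are the fluoride-triggered generation of para-quinone methides from silyl aryl ethers that carry a benzylic leaving group, the 5-endo opening of aryl oxiranes by a pendant hydroxyl, and the quinone-methide cyclisation by which furofuran lignans form. Ring B closes in the 5-exo-trig mode onto the exocyclic quinone-methide carbon (formally the 5-endo opening of the oxirane), and the transient oxirane ring closes by concerted oxygen transfer. C1 is controlled by the face of the epoxidation, which the adjacent pseudo-axial C5 substituent should shield on one side; C2 is controlled by allylic 1,3-strain in 17, where the small C1–O bond eclipses the quinoid ring so that the aryl group ends up exo and cis to the C1 hydroxyl, and the cis fusion is enforced because the C5 tether can reach C2 only from the face opposite the C1 oxygen. The step needs facial selectivity in the epoxidation, chemoselectivity of DMDO for the alkene over the silylated arenes and the benzylic ether C–H, and productive closure by O3 over re-closure of the oxirane; the last is secured because only the O3 addition is a strain-free, rearomatising exit while oxirane re-formation is reversible. Because C2 is trigonal in 17, both alkene isomers of 14 should converge on the same product.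

**Compound list**
1 | vanillin | COc1cc(C=O)ccc1O | starting material
2 | triisopropylsilyl chloride | CC(C)[Si](Cl)(C(C)C)C(C)C | starting material
3 | 3-methoxy-4-(triisopropylsilyloxy)benzaldehyde | COc1cc(C=O)ccc1O[Si](C(C)C)(C(C)C)C(C)C | intermediate
4 | vinylmagnesium bromide | C=C[Mg]Br | starting material
5 | rac-1-[3-methoxy-4-(triisopropylsilyloxy)phenyl]prop-2-en-1-ol | COc1cc(C(O)C=C)ccc1O[Si](C(C)C)(C(C)C)C(C)C | intermediate
6 | tert-butyl hydroperoxide | CC(C)(C)OO | starting material
7 | (R)-[3-methoxy-4-(triisopropylsilyloxy)phenyl][(S)-oxiran-2-yl]methanol | COc1cc([C@@H](O)[C@@H]2CO2)ccc1O[Si](C(C)C)(C(C)C)C(C)C | intermediate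
8 | propargyl bromide | C#CCBr | starting material
9 | (S)-2-{(R)-[3-methoxy-4-(triisopropylsilyloxy)phenyl](prop-2-yn-1-yloxy)methyl}oxirane | COc1cc([C@@H](OCC#C)[C@@H]2CO2)ccc1O[Si](C(C)C)(C(C)C)C(C)C | intermediate
10 | 4-bromo-2,6-dimethoxyphenol | COc1cc(Br)cc(OC)c1O | starting material
11 | tert-butyldimethylsilyl chloride | CC(C)(C)[Si](C)(C)Cl | starting material
12 | (4-bromo-2,6-dimethoxyphenoxy)(tert-butyl)dimethylsilane | COc1cc(Br)cc(OC)c1O[Si](C)(C)C(C)(C)C | intermediate
13 | (S)-2-{(R)-[3-methoxy-4-(triisopropylsilyloxy)phenyl]({3-[4-(tert-butyldimethylsilyloxy)-3,5-dimethoxyphenyl]prop-2-yn-1-yl}oxy)methyl}oxirane | COc1cc([C@@H](OCC#Cc3cc(OC)c(O[Si](C)(C)C(C)(C)C)c(OC)c3)[C@@H]2CO2)ccc1O[Si](C(C)C)(C(C)C)C(C)C | intermediate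
14 | {(2S,3R,4E)-4-[4-(tert-butyldimethylsilyloxy)-3,5-dimethoxybenzylidene]-2-[3-methoxy-4-(triisopropylsilyloxy)phenyl]tetrahydrofuran-3-yl}methanol | COc1cc([C@H]2OC/C(=C/c3cc(OC)c(O[Si](C)(C)C(C)(C)C)c(OC)c3)[C@@H]2CO)ccc1O[Si](C(C)C)(C(C)C)C(C)C | intermediate
15 | dimethyldioxirane (reagent, acetone solution) | CC1(C)OO1 | starting material
16 | spiro-oxirane of 14 (1,5-dioxaspiro[2.4]heptane; oxirane oxygen on the ring-A face that carries H-5, anti to the hydroxymethyl group; not isolated) | COc1cc([C@H]2OC[C@@]3(O[C@H]3c4cc(OC)c(O[Si](C)(C)C(C)(C)C)c(OC)c4)[C@@H]2CO)ccc1O[Si](C(C)C)(C(C)C)C(C)C | intermediate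
17 | para-quinone methide (ring A with tertiary C1–OH, free C4–OH and free guaiacyl phenol; C2 is the exocyclic carbon of a 2,6-dimethoxy-para-quinone methide; not isolated) | COc1cc([C@H]2OC[C@](O)(C=C3C=C(OC)C(=O)C(OC)=C3)[C@@H]2CO)ccc1O | intermediate
18 | fraxiresinol, (1S,2R,5R,6S)-2-(4-hydroxy-3,5-dimethoxyphenyl)-6-(4-hydroxy-3-methoxyphenyl)-3,7-dioxabicyclo[3.3.0]octan-1-ol | COc1cc([C@H]2OC[C@]3(O)[C@@H](c4cc(OC)c(O)c(OC)c4)OC[C@H]23)ccc1O | target

**Totals**
Total step count: 8. Longest linear sequence: 7 steps (steps 1, 2, 3, 4, 6, 7, 8).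

**Steps most likely to fail**

1. Step 8. What may go wrong: poor facial selectivity in the epoxidation (attack syn to the C5 hydroxymethyl group gives an oxirane that cannot close a cis-fused ring B), or intermolecular trapping and oligomerisation of the quinone methide under the basic fluoride conditions. The fallback sets out from 14 and comes back at 18, and replaces the base-triggered cascade by a stepwise dihydroxylation and acid cyclodehydration. Catalytic OsO4 with NMO in acetone–water should dihydroxylate the C1=C2 alkene from the less hindered face to give the triol F1, a stable compound at which diastereomers can be separated. Camphorsulfonic acid in CH2Cl2 at 0 °C should then ionise the electron-rich benzylic C2–OH, and capture of the cation by the C4 hydroxyl gives the bis-silyl ether of fraxiresinol F2. TBAF with AcOH in THF removes both silyl groups to give 18.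

2. Step 7. What may go wrong: trapping of the C5 radical by a second Cp2TiCl followed by β-elimination (deoxygenation to the allyl ether) before cyclisation, or insufficient trans selectivity at C5. The fallback sets out from 13 and comes back at 17, and replaces the radical closure by a stereospecific two-electron closure. Pd(PPh3)4-catalysed syn-hydrostannation of 13 with Bu3SnH should place tin on C1, the alkyne carbon next to the propargylic CH2, to give the alkenylstannane F3. Tin–lithium exchange (n-BuLi, THF, −78 °C) and then BF3·OEt2 should let the alkenyllithium open the oxirane at C5 in the 5-exo-tet mode with inversion, which translates the defined (S)-oxirane centre into the required trans C5/C6 relationship and gives the Z isomer of 14 F4. Under the conditions of step 8 this gives the C2-epimeric spiro-oxirane F5, which opens to the same quinone methide 17 because C2 becomes trigonal.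

3. Step 3. What may go wrong: insufficient rate difference between the enantiomers of the slowly reacting terminal vinyl carbinol, so that 7 forms with eroded enantiomeric purity. The fallback sets out from 5 and comes back at 7, and separates the enantiomers by enzymatic acylation before any epoxidation. Immobilised Candida antarctica lipase B with vinyl acetate should acylate the (R)-enantiomer to the (R)-acetate F7 and leave the (S)-alcohol F6. F6 is then epoxidised to completion with Ti(OiPr)4, D-(−)-diisopropyl tartrate and t-BuOOH, now a matched asymmetric epoxidation of a single enantiomer, to give 7.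

**Further compounds**
F1 | step 8 | (S)-[4-(tert-butyldimethylsilyloxy)-3,5-dimethoxyphenyl]{3-hydroxy-4-(hydroxymethyl)-5-[3-methoxy-4-(triisopropylsilyloxy)phenyl]tetrahydrofuran-3-yl}methanol (triol, C1–OH on the face of H-5) | COc1cc([C@H]2OC[C@](O)([C@@H](O)c3cc(OC)c(O[Si](C)(C)C(C)(C)C)c(OC)c3)[C@@H]2CO)ccc1O[Si](C(C)C)(C(C)C)C(C)C
F2 | step 8 | fraxiresinol bis-silyl ether (syringyl O-TBS, guaiacyl O-TIPS) | COc1cc([C@H]2OC[C@]3(O)[C@@H](c4cc(OC)c(O[Si](C)(C)C(C)(C)C)c(OC)c4)OC[C@H]23)ccc1O[Si](C(C)C)(C(C)C)C(C)C
F3 | step 7 | (E)-alkenylstannane from syn-hydrostannation of 13 (tributyltin on C1, aryl cis to the CH2O group) | COc1cc([C@@H](OC/C(=C\c3cc(OC)c(O[Si](C)(C)C(C)(C)C)c(OC)c3)[Sn](CCCC)(CCCC)CCCC)[C@@H]2CO2)ccc1O[Si](C(C)C)(C(C)C)C(C)C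
F4 | step 7 | {(2S,3R,4Z)-4-[4-(tert-butyldimethylsilyloxy)-3,5-dimethoxybenzylidene]-2-[3-methoxy-4-(triisopropylsilyloxy)phenyl]tetrahydrofuran-3-yl}methanol (Z isomer of 14) | COc1cc([C@H]2OC/C(=C\c3cc(OC)c(O[Si](C)(C)C(C)(C)C)c(OC)c3)[C@@H]2CO)ccc1O[Si](C(C)C)(C(C)C)C(C)C
F5 | step 7 | spiro-oxirane of F4 (C2 epimer of 16) | COc1cc([C@H]2OC[C@@]3(O[C@@H]3c4cc(OC)c(O[Si](C)(C)C(C)(C)C)c(OC)c4)[C@@H]2CO)ccc1O[Si](C(C)C)(C(C)C)C(C)C
F6 | step 3 | (S)-1-[3-methoxy-4-(triisopropylsilyloxy)phenyl]prop-2-en-1-ol | COc1cc([C@@H](O)C=C)ccc1O[Si](C(C)C)(C(C)C)C(C)C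
F7 | step 3 | (R)-1-[3-methoxy-4-(triisopropylsilyloxy)phenyl]prop-2-en-1-yl acetate | COc1cc([C@H](OC(C)=O)C=C)ccc1O[Si](C(C)C)(C(C)C)C(C)C
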